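What is left of J once the L in a flask has gone?

| setting | south | north | north-west | summer | midnight | autumn | dusk |
|---|---|---|---|---|---|---|---|
| L | 0.017 M | 0.079 M | 0.37 M | 0.015 M | 0.050 M | 0.15 M | 0.50 M |
| J | 0.15 M | 0.15 M | 0.15 M | 0.150 M | 0.150 M | 0.150 M | 0.150 M |
| remark | run made earlier | run made earlier | run made earlier |  |  |  |  |
| time |  |  |  | 8.0 d | 8.0 d | 8.0 d | 8.0 d |

- south (time / d: D / %, Q / %): 0.833: 9.2, 8.9; 1.67: 18.2, 22.8; 2.50: 21.2, 33.9; 3.00: 20.9, 39.3; 4.00: 19.0, 46.3
- north (time / d: D / %, Q / %): 0.333: 2.4, 2.0; 0.625: 5.6, 5.5; 1.04: 11.3, 11.6; 2.00: 18.2, 25.1; 4.00: 19.7, 40.9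
- north-west (time / d: D / %, Q / %): 0.333: 2.0, 1.4; 1.04: 7.8, 8.9; 1.67: 10.1, 14.7; 3.00: 8.3, 20.8; 4.00: 7.0, 23.0

(each reading ± 0.3 percentage points)

- "hardly changes" means that all values lie within two and a half points (for a concentration: within two and a half percent of the largest)

* share of D in all that became D or Q or G for summer, midnight, autumn, dusk, in this order
* how the row runs (falls, then rises / hardly changes / rises all the way / falls all the way / rises, then falls)

**Examiner:** Start with J. **Answer:** If each L takes one J, the fraction of J left is one minus [L] over [J], as charged, which gives 90.0% for summer and 66.7% for midnight.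

**Examiner:** And dusk? **Answer:** In dusk [L] is above [J], so J is the limiting reagent. I carry the ceiling, [J] over [L] as charged, which is the part of L that can end as D, Q or G: 30.0%.

**Examiner:** G is not read in the earlier runs, so what is that worth? **Answer:** The ceiling is my assumption, but it gives a way to reckon G. The north-west ceiling is 40.5%, while the readings of D plus Q come to 30.0% after 4.00 d. That leaves 11 percentage points for G if J is spent by then and G is the one unread thing that took it. The area under north-west's D readings is 0.293 d in fractions of the charge, so if the loss is first-order, my estimate for D is about 0.359 d⁻¹.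

**Examiner:** Then dusk's share? **Answer:** I take north-west's D over its ceiling, 17.3% at 4.00 d, as a stand-in for dusk. If no new D forms, the remaining 4.00 d leave a fraction 23.7% of D, so my estimate for dusk is about 4.10%.

**Examiner:** And below dusk? **Answer:** South and north read D 19.0% and 19.7% at 4.00 d, so I expect summer and midnight to be alike. North-west's D reading at 1.04 d is below north's at 1.04 d, with more L on the same [J], so I read D as delayed there. Autumn, with [L] equal to [J], should then hold more late D. My commitment is that the row rises, then falls.

The forecast gives 4%, 4%, 3.5%, 3.5%, hardly changes, on the ground of “a few percent at 8 d at every L”. My dusk estimate stands near the forecast's value, but we part at autumn, where I expect a rise.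

The flask gives 6.42%, 7.58%, 11.1%, 3.16%, so the row rises, then falls, turning at 0.14 M of L.

    X → Q (k = 6.37 × 10⁻⁴ min⁻¹)
    L + J → X (k = 0.00199 L mol⁻¹ min⁻¹)
    D → G (k = 2.39 × 10⁻⁴ min⁻¹)
    J + Z → D (k = 0.00816 L mol⁻¹ min⁻¹)
    L → Z (k = 2.31 × 10⁻⁴ min⁻¹)

At 8.00 d autumn holds D 9.87% and Z 8.18% of the L charged, with J 10.5% of its own charge still present. In dusk, D, Q and G add up to 30.0% of the L charged, against the ceiling of 30.0%. In midnight, J stands at 67.0% of its charge, against the reckoned 66.7%.

All runs are calculated with constants of no real substance; scatter was added.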